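Temperature shifts the balance between E and D, and time brings a flask towards that balance.

| flask | L | temperature | remark | time |
|---|---|---|---|---|
| Sunday's | 1.3 M | 12 °C | run made earlier |  |
| Thursday's | 3 M | 29 °C | run made earlier |  |
| maple | 2.0 M | 5 °C |  | 3.0 h |
| larch | 2.0 M | 35 °C |  | 3.0 h |

- Sunday's (time / h: E / %, D / %): 0.200: 34.9, 18.1; 0.417: 35.0, 24.9; 1.00: 24.7, 32.5; 2.50: 19.7, 30.4
- Thursday's (time / min: E / %, D / %): 12.0: 7.2, 40.6; 25.0: 6.0, 36.9; 40.0: 4.9, 30.7; 50.0: 5.0, 30.3

(standard deviation of a reading: 1 percentage point)

- the flask that comes out highest in share of E in all that became E or D or G, or "all alike" when all lie within 1.5 percentage points (maple / larch / all alike)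
- share of E in all that became E or D or G, maple
- share of E in all that became E or D or G, larch



**Examiner:** What do the runs show of E against D?

**Candidate:** Call the ratio E/D r. In Thursday's run r goes from 0.177 to 0.165, which is flat within the scatter, so I pool its readings to 0.167 and read that as equilibrium. In Sunday's run r falls from 0.760 at 1.00 h to 0.648 at 2.50 h. I take this last reading as near equilibrium, though it may still be falling.

**Examiner:** How do you carry r to new temperatures?

**Candidate:** I treat r as an equilibrium constant and assume that ln r runs straight in inverse absolute temperature. The two runs give 57.2 kJ mol⁻¹, which I call the balance heat W: the gas constant times the change of ln r per unit of inverse absolute temperature. So r comes to 1.19 for maple and 0.107 for larch.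

**Examiner:** But the question asks for a share, and G was never read.

**Candidate:** Leaving G out gives the balance share r/(1+r), the split under thermodynamic control. Any G in the denominator lowers the true share below E/(E+D).

**Examiner:** Is cold maple at balance in its time?

**Candidate:** Not surely. If cooling from Sunday's temperature slows rates by a factor 2, which is my assumption, maple's 3.0 h counts as 1.50 h of Sunday's run. That lies between Sunday's readings at 1.00 h and 2.50 h, so maple's r may stand above equilibrium, which raises the share while G lowers it. I commit to 54.3 % for maple and 9.67 % for larch, so I name maple as the higher.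

The forecast also names maple, but with lower figures than mine: 27 % for maple and 3 % for larch. Of Thursday's ratio it says: “which looks like E⇌D equilibrium”.

The flask gives 52.8 % for maple and 8.59 % for larch, so maple stands higher.

    L ⇌ E (K = 2.70, k = 0.0570 min⁻¹, Ea = 76.0 kJ mol⁻¹, ΔH = −43.0 kJ mol⁻¹)
    L ⇌ G (K = 0.440, k = 0.0330 min⁻¹, Ea = 89.0 kJ mol⁻¹, ΔH = −12.0 kJ mol⁻¹)
    L ⇌ D (K = 2.20, k = 0.0180 min⁻¹, Ea = 84.0 kJ mol⁻¹, ΔH = 16.0 kJ mol⁻¹)
    2 L → Z (k = 0.0140 M⁻¹ min⁻¹, Ea = 59.0 kJ mol⁻¹)
    (constants at 5 °C)

At 3.00 h maple holds E and D in the ratio 1.35, against my 1.19, with G at 4.46 % of the L charged. For a further flask, maple's charge run at −20 °C, W gives r = 13.7 and a balance share of 93.2 %. That flask holds, at 3.00 h, E 23.1 % and D 5.01 % of the L charged, with L 34.3 % left, and its share is 65.8 %.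

(Readings and results stem from a simulated flask with made-up constants; the scatter is artificial.)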